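**Retrosynthetic overview**
1. Meridianin F ⇒ the 2-aminopyrimidine ring is built last, by condensing guanidine onto an indol-3-yl enaminone; the N-tosyl group is lost in the same basic operation.
2. Enaminone ⇒ 3-acetyl-5,6-dibromo-1-tosylindole + DMF-DMA: the key C–C bond (acetyl CH3 carbon to the formyl-equivalent carbon) is made by an intermolecular Mannich-type condensation.
3. 3-Acetyl-1-tosylindole ⇒ Friedel–Crafts C3-acylation of 5,6-dibromo-1-tosylindole ⇒ 5,6-dibromoindole.
4. 5,6-Dibromoindole ⇒ methyl indole-3-carboxylate by regioselective dibromination, saponification and decarboxylation (the ester blocks C3 and deactivates C2 during bromination).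
5. Ring order: the indole is bought, the pyrimidine is formed last.

Assumption: the target is achiral (no stereocentres, so there is no enantiomer to control), and transient salts (carboxylate, indolide, free guanidine) are treated as forms of the numbered compound.

**Route**

Step 1
Reactants: 1 methyl 1H-indole-3-carboxylate; 2 bromine
Product: 3 methyl 5,6-dibromo-1H-indole-3-carboxylate
Conditions: Br2 (2.2 equiv), AcOH, rt
Reagents that add atoms: bromine, BrBr
Why: Electrophilic aromatic bromination; the 3-ester deactivates C2 and the pyrrole ring, so both bromines enter the benzo ring at C5 and C6, the known selectivity for this substrate.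

Step 2
Reactants: 3 methyl 5,6-dibromo-1H-indole-3-carboxylate; 4 sodium hydroxide
Product: 5 5,6-dibromo-1H-indole-3-carboxylic acid
Conditions: NaOH, MeOH/H2O, reflux; then aq. HCl, 0 °C
Reagents that add atoms: sodium hydroxide, [Na+].[OH-]
Why: Ester saponification (slow for this vinylogous carbamate, hence reflux); aryl bromides are inert to hydroxide and the acid precipitates on cold acidification.

Step 3
Reactants: 5 5,6-dibromo-1H-indole-3-carboxylic acid
Product: 6 5,6-dibromo-1H-indole
Conditions: Ag2CO3 (10 mol %), AcOH (5 mol %), DMSO, 120 °C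
Reagents that add atoms: none
Why: Protodecarboxylation; indole-3-carboxylic acids lose CO2 readily through ipso-metalation/protonation at the nucleophilic C3, and Ag(I) does not touch aryl bromides.

Step 4
Reactants: 6 5,6-dibromo-1H-indole; 7 p-toluenesulfonyl chloride
Product: 8 5,6-dibromo-1-tosyl-1H-indole
Conditions: NaH, THF, 0 °C; then TsCl, 0 °C → rt
Reagents that add atoms: p-toluenesulfonyl chloride, Cc1ccc(cc1)S(Cl)(=O)=O
Why: N-sulfonylation of the sodium indolide; the tosyl group prevents N-methylation by DMF-DMA in step 6 and is removable by base at the end.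

Step 5
Reactants: 8 5,6-dibromo-1-tosyl-1H-indole; 9 acetyl chloride
Product: 10 1-(5,6-dibromo-1-tosyl-1H-indol-3-yl)ethan-1-one
Conditions: AcCl, AlCl3 (3 equiv), CH2Cl2, 0 °C → rt
Reagents that add atoms: acetyl chloride, CC(Cl)=O
Why: Friedel–Crafts acylation; N-sulfonylindoles acylate at C3, the dibrominated benzo ring is too deactivated to compete, and AlCl3 acts as promoter and is released as its hydrate on quench.

Step 6
Reactants: 10 1-(5,6-dibromo-1-tosyl-1H-indol-3-yl)ethan-1-one; 11 N,N-dimethylformamide dimethyl acetal (DMF-DMA)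
Product: 13 (E)-1-(5,6-dibromo-1-tosyl-1H-indol-3-yl)-3-(dimethylamino)prop-2-en-1-one, via Mannich adduct 12 (not isolated)
Conditions: DMF-DMA (4 equiv), DMF, 110 °C
Reagents that add atoms: DMF-DMA, COC(OC)N(C)C
Why: Mannich-type condensation: the ketone enol(ate) adds to the methoxymethylene-iminium ion released from DMF-DMA to form the key C–C bond, and loss of MeOH from the adduct gives the conjugated (thermodynamic) E-enaminone.

Step 7
Reactants: 13 (E)-1-(5,6-dibromo-1-tosyl-1H-indol-3-yl)-3-(dimethylamino)prop-2-en-1-one; 14 guanidine hydrochloride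
Product: 16 meridianin F [4-(5,6-dibromo-1H-indol-3-yl)pyrimidin-2-amine], via N-tosyl meridianin F 15 (not isolated)
Conditions: guanidine·HCl, K2CO3, 2-methoxyethanol, reflux; then 2 M aq. KOH, 80 °C
Reagents that add atoms: guanidine hydrochloride, NC(=N)N.Cl
Why: Cyclocondensation of the 1,3-bielectrophile with guanidine (aza-Michael addition/elimination of Me2NH, then cyclodehydration) gives the 2-aminopyrimidine, and the N-sulfonyl group on the electron-poor indole is cleaved by the hot base, the KOH finish completing it.

**Compound list**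
1 | methyl 1H-indole-3-carboxylate | COC(=O)c1c[nH]c2ccccc12 | starting material
2 | bromine | BrBr | starting material
3 | methyl 5,6-dibromo-1H-indole-3-carboxylate | COC(=O)c1c[nH]c2cc(Br)c(Br)cc12 | intermediate
4 | sodium hydroxide | [Na+].[OH-] | starting material
5 | 5,6-dibromo-1H-indole-3-carboxylic acid | OC(=O)c1c[nH]c2cc(Br)c(Br)cc12 | intermediate
6 | 5,6-dibromo-1H-indole | c1c[nH]c2cc(Br)c(Br)cc12 | intermediate
7 | p-toluenesulfonyl chloride | Cc1ccc(cc1)S(Cl)(=O)=O | starting material
8 | 5,6-dibromo-1-tosyl-1H-indole | Cc1ccc(cc1)S(=O)(=O)n1ccc2cc(Br)c(Br)cc12 | intermediate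
9 | acetyl chloride | CC(Cl)=O | starting material
10 | 1-(5,6-dibromo-1-tosyl-1H-indol-3-yl)ethan-1-one | CC(=O)c1cn(S(=O)(=O)c2ccc(C)cc2)c2cc(Br)c(Br)cc12 | intermediate
11 | N,N-dimethylformamide dimethyl acetal | COC(OC)N(C)C | starting material
12 | Mannich adduct: 1-(5,6-dibromo-1-tosyl-1H-indol-3-yl)-3-(dimethylamino)-3-methoxypropan-1-one (racemic, transient, not isolated) | COC(N(C)C)CC(=O)c1cn(S(=O)(=O)c2ccc(C)cc2)c2cc(Br)c(Br)cc12 | intermediate
13 | (E)-1-(5,6-dibromo-1-tosyl-1H-indol-3-yl)-3-(dimethylamino)prop-2-en-1-one | CN(C)/C=C/C(=O)c1cn(S(=O)(=O)c2ccc(C)cc2)c2cc(Br)c(Br)cc12 | intermediate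
14 | guanidine hydrochloride | NC(=N)N.Cl | starting material
15 | N-tosyl meridianin F: 4-(5,6-dibromo-1-tosyl-1H-indol-3-yl)pyrimidin-2-amine (not isolated) | Cc1ccc(cc1)S(=O)(=O)n1cc(-c2ccnc(N)n2)c2cc(Br)c(Br)cc12 | intermediate
16 | meridianin F, 4-(5,6-dibromo-1H-indol-3-yl)pyrimidin-2-amine (achiral) | Nc1nccc(-c2c[nH]c3cc(Br)c(Br)cc23)n1 | target

**Totals**
Total step count: 7. Longest linear sequence: 7 steps (1 → 16).

**Three steps most likely to fail, with fallbacks**

Step 3 (protodecarboxylation of 5). The two bromines make C3 less nucleophilic, so CO2 loss may stall or need temperatures at which the free indole degrades. The fallback keeps the carboxyl carbon and turns it into the acetyl carbonyl. It sets out from acid 5: CDI in THF followed by MeNHOMe·HCl gives the Weinreb amide 5,6-dibromo-N-methoxy-N-methyl-1H-indole-3-carboxamide F1. NaH/TsCl in THF then gives 5,6-dibromo-N-methoxy-N-methyl-1-tosyl-1H-indole-3-carboxamide F2. MeMgBr in THF at 0 °C (the chelated tetrahedral intermediate stops at the ketone, and MeMgBr does not exchange aryl bromides) gives ketone 10, where the route is rejoined. This also bypasses step 5.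

Step 5 (Friedel–Crafts acylation of 8). The substrate is deactivated by both the sulfonyl group and the two bromines, so acylation may be slow, and excess AlCl3 can cause partial desulfonylation. The fallback acylates before the nitrogen is deactivated. It sets out from 6: Et2AlCl and acetyl chloride in CH2Cl2 at 0 °C (C3-selective acylation of the N–Al indolide) give 1-(5,6-dibromo-1H-indol-3-yl)ethan-1-one F3. N-tosylation of this more acidic NH (NaH, TsCl, THF) returns to the route at 10.

Step 7 (one-pot pyrimidine formation and desulfonylation of 13). Sulfonyl transfer to the alkoxide solvent can generate an alkylating sulfonate ester and hence N-alkylated by-products, or the detosylation may be incomplete. The fallback separates the two events and builds the ring on the free indole. It sets out from 13: TBAF in refluxing THF removes the sulfonyl group to give (E)-1-(5,6-dibromo-1H-indol-3-yl)-3-(dimethylamino)prop-2-en-1-one F4. This is condensed with guanidine (from 14 and NaOEt, EtOH, reflux) to arrive directly at 16.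

**Further compounds**
F1 | step 3 | 5,6-dibromo-N-methoxy-N-methyl-1H-indole-3-carboxamide | CON(C)C(=O)c1c[nH]c2cc(Br)c(Br)cc12
F2 | step 3 | 5,6-dibromo-N-methoxy-N-methyl-1-tosyl-1H-indole-3-carboxamide | CON(C)C(=O)c1cn(S(=O)(=O)c2ccc(C)cc2)c2cc(Br)c(Br)cc12
F3 | step 5 | 1-(5,6-dibromo-1H-indol-3-yl)ethan-1-one | CC(=O)c1c[nH]c2cc(Br)c(Br)cc12
F4 | step 7 | (E)-1-(5,6-dibromo-1H-indol-3-yl)-3-(dimethylamino)prop-2-en-1-one | CN(C)/C=C/C(=O)c1c[nH]c2cc(Br)c(Br)cc12
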